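A leftover is where I begin: at its last reading, 86 min, the amber run still holds 24.2% of its charge of starting material, and at 86 min the red run holds 8.80%. The question that matters most to me is what the grey run keeps at 86 min.

the same everywhere: catalyst 5.00 mM

| flask | starting material | partner | time |
|---|---|---|---|
| amber | 50.0 mM | 150 mM |  |
| red | 25.0 mM | 125 mM |  |
| green | 50.0 mM | 220 mM |  |
| grey | 13.0 mM | 37.0 mM | 86 min |

- amber run (time / min: [starting material] / mM): 4.9: 46.7; 15: 39.3; 28: 28.7; 45: 19.5; 64: 13.8; 86: 12.1
- red run (time / min: [starting material] / mM): 4.9: 24.0; 15: 17.3; 28: 13.3; 45: 9.5; 64: 5.9; 86: 2.2
- green run (time / min: [starting material] / mM): 4.9: 48.0; 15: 38.7; 28: 29.9; 45: 20.4; 64: 15.5; 86: 12.2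

(scatter of a reading: 0.8 mM)

* apparent order in [partner] of the starting rate, round the charge of the amber run (the rate where two percent of its starting material have turned into product)
* apparent order in [starting material] of the starting rate, round the charge of the amber run (the rate where two percent of its starting material have turned into product) (one fixed amount of product, the same in the runs compared)
* the red run starts with 25.0 mM less of starting material and of partner than the amber run, and with no product. Compared where both hold the same amount of starting material, once fifteen percent of what the red run was charged with has turned into product, is the red run faster, slower or alike (within a tenth)?
* starting material in the grey run at 86 min, as a share of the starting material charged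

- Overall: starting material + partner -> product, with catalyst as catalyst.
- Constant volume, constant temperature.
- The analysis sees a species whether free or bound.
- "The second partner" is partner.
- An order is taken over about fifteen percent of the charge, up and down.

I draw the amber curve in shares of its charge. Between its first and third readings the share falls by 0.0156 min⁻¹, and a straight line at that slope from a full charge would reach zero at 64.1 min. But the amber reading at 64 min is still 27.6%, so the knee lies before that time. Over the last two amber readings the slope is 0.001545 min⁻¹, ten times smaller, and the amber readings seem to flatten toward a level near 24.2%.

The red curve, from half the amber charge, still lies on the amber one at 45 min, with 38.0% against 39.0%, and then parts downward. Over its last two readings the red share falls by 0.006727 min⁻¹, faster than the amber share, with no level in sight.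

For the ends I go to logarithms. The red run has fallen by 1.06 decades; this decade count, the power of ten by which a run's share of starting material has fallen at 86 min, is what I carry. The scatter of 0.8 mM on that last red reading spreads it from 0.921 to 1.25. The amber run reads 0.616 and the green run 0.613, although the green run has more partner, 220 mM against 150 mM.

The grey run is charged with a quarter of the amber charge, less than the 37.9 mM the amber run had used by its last reading. If the amber level goes with the amount turned, which is my guess and no more, the grey run meets no level. On that guess I put the grey run on the red count, which leaves 8.80%. The weak spot is its partner, 37.0 mM, lower than in any run read.

The forecast gives 0.05 for the order in partner, 0.3 for the order in starting material, faster for the red run, and 12% for the grey run, above my figure. Its words on the grey run are these: “Grey has little product, but its low partner may slow it.”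

The flask gives −0.43 for the order in partner, 0.88 for the order in starting material, alike for the red run, and 8.84% for the grey run.

    catalyst + starting material ⇌ catalyst-substrate complex (8.760 L mol⁻¹ min⁻¹, 0.02520 min⁻¹)
    catalyst-substrate complex + partner → product + catalyst (27.66 L mol⁻¹ min⁻¹)
    catalyst + partner ⇌ idle catalyst-reagent complex, settled at all times (16.20 L mol⁻¹)
    2 partner → lost reagent (0.4746 L mol⁻¹ min⁻¹)

That grey share is 1.05 decades, against the 1.06 read on the red run. Product comes to half of the charge at 31.9 min in the red run and at 34.9 min in the amber run, which is 0.301 decades in each. From that mark to the last reading the red run falls 0.759 more decades, and the amber run 0.315.

The numbers in the tables come from a simulation for an exercise; scatter was added.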